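Thursday's flask, charged like Saturday's but with 0.240 M of product added, has made 0.508 M of new product by 29 h against Saturday's 0.511 M, a gap of 3.00 mM, smaller than the 0.004 M scatter of one reading, so added product can be set aside and the first question is where such a flask stops.

| setting | Saturday's | Wednesday's | Thursday's | Sunday's | Tuesday's |
|---|---|---|---|---|---|
| starting material | 0.800 M | 0.800 M | 0.800 M | 2.40 M | 0.260 M |
| reagent | 0.800 M | 1.60 M | 0.800 M | 0.800 M | 0.800 M |
| free catalyst | 0.0240 M | 0.0240 M | 0.0240 M | 0.0240 M | 0.00790 M |
| product |  |  | 0.240 M |  |  |
| time |  |  |  |  | 29 h |

- Saturday's run (time / h: [product] / M): 1.2: 0.117; 2.6: 0.217; 5.8: 0.341; 13: 0.458; 29: 0.511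
- Wednesday's run (time / h: [product] / M): 1.2: 0.200; 2.6: 0.342; 5.8: 0.495; 13: 0.594; 29: 0.623
- Thursday's run (time / h: [product] / M): 1.2: 0.353; 2.6: 0.452; 5.8: 0.579; 13: 0.694; 29: 0.748
- Sunday's run (time / h: [product] / M): 1.2: 0.230; 2.6: 0.412; 5.8: 0.619; 13: 0.749; 29: 0.792

(standard deviation of a reading: 0.004 M)

- how the opening rate goes with [starting material] round the charge of the Saturday's run: the exponent of the rate at two percent of starting material gone to product (one fixed amount of product, the same in the runs compared)
- how the opening rate goes with [reagent] round the charge of the Saturday's run: the exponent of the rate at two percent of starting material gone to product
- product in the Tuesday's run at 29 h, as a share of the starting material charged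

- Overall: starting material + reagent -> product, with free catalyst as catalyst.
- Constant volume, constant temperature.
- Bound and free are read together.
- "The second partner" is reagent.
- An order is taken over about fifteen percent of the charge, up and down.

Saturday's flask has made 0.511 M by 29 h, which is 63.9% of its charge, and its last 16.0 h add 0.0530 M, less than the 0.117 M of its first 1.2 h, although 0.289 M of the starting material charged has not become product.

So how long does such a flask effectively work? The first reading gives an opening constant, a pseudo-first-order rate per starting material charged, of 0.122 /h. The working time is the time for which that constant, held steady, would turn the share reached at the last reading: minus the logarithm of the share unturned, divided by the constant. Saturday's flask gives 8.35 h, Thursday's 8.56 h, and Sunday's, with 2.40 M of starting material on the same catalyst, a shorter 5.01 h.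

Which working time belongs to Tuesday's flask? It has Saturday's reagent and Saturday's starting material per catalyst, 32.9 against 33.3, so my reckoning carries Saturday's value. Its opening constant needs two scalings: first order in catalyst, which I assume, and the order in starting material across Saturday's and Sunday's first readings, 0.615, a wide-span figure and not the local one asked. That gives 0.0618 /h, and over Saturday's working time a share of 40.3%.

The forecast puts the local orders at 0.75 in starting material and 0.87 in reagent, and Tuesday's share at 38%, lower than mine, calling it “an estimate rather than a fit”.

Round Saturday's charge the orders come out at 0.76 in starting material and 0.87 in reagent, and Tuesday's flask reaches 39.7%.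

    free catalyst + starting material ⇌ catalyst-substrate complex, settled at all times (0.1970 /M)
    catalyst-substrate complex + reagent ⇌ ternary complex, settled at all times (1.740 /M)
    ternary complex → product + free catalyst (30.92 /h)
    free catalyst + reagent → spent catalyst + reagent (0.08856 /M/h)
    starting material → decomposed substrate (0.04068 /h)

Read back from 39.7%, Tuesday's working time is 8.19 h. It stays that short because of two losses acting together, free catalyst going to spent catalyst and starting material going to decomposed substrate: Tuesday's run without the first path reaches 54.9%, a working time of 12.9 h, and without the second 53.6%, a working time of 12.4 h.

The data were computed with constants of no real substance; scatter was added.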